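**Retrosynthetic overview**
1. The target comes from a triol by oxidation of the one secondary alcohol; the C6-methyl alkene of ring C comes from a cycloheptanone through its enol triflate.
2. Ring C (seven-membered) is made last, in the step that joins the two halves: a cis-hydrindan-5-one is expanded 6→7 by a 1,2-shift of its quaternary α-carbon onto a carbenoid carbon carried by the ring A/B half (forms C4–C5, sets C5).
3. Ring A/B half: ring B is a bought cyclohexenone; anti conjugate addition builds the quaternary carbon, enolate allylation brings the three-carbon arm, and ring A (oxepane) is closed by 7-endo epoxide opening.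
4. Ring D half: a bought cyclopentenone (ring D) receives the six-membered precursor of ring C in an enantioselective Diels–Alder step; the C1 carbinol follows by methylenation and hydration.
5. Order of ring formation: B (bought) → A; D (bought) → six-membered ring; ring C by expansion at the coupling.

Assumption: rings are lettered A (oxepanone), B (cyclohexane), C (seven-membered carbocycle), D (cyclopentane); locants follow 1-benzoxepine and azulene numbering; where a name and its SMILES could be read differently, the SMILES holds.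

**Route**

Step 1
Reactants: 1 2-methylcyclohex-2-en-1-one
Product: 2 (S)-2-methylcyclohex-2-en-1-ol
Conditions: (R)-1-methyl-3,3-diphenyltetrahydro-1H,3H-pyrrolo[1,2-c][1,3,2]oxazaborole (10 mol %), BH3·SMe2, THF, −20 °C
Reagents that add atoms: none
Why: Corey–Bakshi–Shibata reduction, in which the trisubstituted alkenyl arm is the large group so that the (R)-catalyst delivers hydride to the face giving the (S)-carbinol, the centre that becomes the oxygen-bearing ring-fusion carbon of rings A/B.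

Step 2
Reactants: 2 (S)-2-methylcyclohex-2-en-1-ol
Product: 3 (S)-triethyl[(2-methylcyclohex-2-en-1-yl)oxy]silane
Conditions: Et3SiCl, imidazole, CH2Cl2, 0 °C → rt
Reagents that add atoms: chlorotriethylsilane, CC[Si](Cl)(CC)CC
Why: Standard silylation of a secondary allylic alcohol, with the triethylsilyl group chosen because it survives cuprate and enolate chemistry yet is lost under the acid of step 6.

Step 3
Reactants: 3 (S)-triethyl[(2-methylcyclohex-2-en-1-yl)oxy]silane
Product: 4 (S)-3-methyl-4-(triethylsilyloxy)cyclohex-2-en-1-one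
Conditions: Rh2(cap)4 (cap = caprolactamate, 1 mol %), t-BuOOH (5 equiv, decane), K2CO3, CH2Cl2, rt
Reagents that add atoms: tert-butyl hydroperoxide, CC(C)(C)OO
Why: Allylic C–H oxidation with the Rh2(cap)4/t-BuOOH system attacks the ring CH2 next to the unsubstituted alkene carbon (the carbinol C–H is shielded by the silyl ether) and gives the γ-silyloxy enone without touching the stereocentre.

Step 4
Reactants: 4 (S)-3-methyl-4-(triethylsilyloxy)cyclohex-2-en-1-one; 5 5-bromo-2-methylpent-2-ene; 6 allyl iodide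
Product: 10 (3S,4S)-3-methyl-3-(4-methylpent-3-en-1-yl)-2-(prop-2-en-1-yl)-4-(triethylsilyloxy)cyclohexan-1-one as a C2 epimer mixture, via Grignard reagent 7 (not isolated), via trimethylsilyl enol ether 8 (not isolated), via lithium enolate 9 (not isolated)
Conditions: 5, Mg, THF, rt; then 4, CuBr·SMe2 (10 mol %), Me3SiCl, THF, −78 → −40 °C; volatiles off; MeLi, THF, 0 °C; then 6, DMPU, −78 → 0 °C
Reagents that add atoms: none
Why: Copper-catalysed conjugate addition of the Grignard reagent with Me3SiCl occurs anti to the neighbouring silyloxy group and so sets the quaternary carbon with the ring-A chain trans to oxygen, after which the regiodefined lithium enolate is C-allylated; the α-centre forms as a mixture and is settled in step 6.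

Step 5
Reactants: 10 (3S,4S)-3-methyl-3-(4-methylpent-3-en-1-yl)-2-(prop-2-en-1-yl)-4-(triethylsilyloxy)cyclohexan-1-one
Product: 11 (3S,4S)-3-{2-[(2R)-3,3-dimethyloxiran-2-yl]ethyl}-3-methyl-2-(prop-2-en-1-yl)-4-(triethylsilyloxy)cyclohexan-1-one as a C2 epimer mixture
Conditions: 1,2:4,5-di-O-isopropylidene-β-D-erythro-hexo-2,3-diulo-2,6-pyranose (Shi ketone, 30 mol %), KHSO5 (as 2KHSO5·KHSO4·K2SO4), K2CO3, Bu4NHSO4, MeCN/dimethoxymethane/aq. buffer pH 10.5, 0 °C
Reagents that add atoms: potassium peroxymonosulfate, [K+].[O-]S(=O)(=O)OO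
Why: Shi asymmetric epoxidation, in which the chiral dioxirane oxidises only the electron-rich trisubstituted alkene (the terminal allyl alkene is inert) and catalyst control gives the (R)-epoxide so that later intermediates are single diastereomers.

Step 6
Reactants: 11 (3S,4S)-3-{2-[(2R)-3,3-dimethyloxiran-2-yl]ethyl}-3-methyl-2-(prop-2-en-1-yl)-4-(triethylsilyloxy)cyclohexan-1-one
Product: 14 (3R,5aS,6S,9aS)-3-hydroxy-2,2,5a-trimethyl-6-(prop-2-en-1-yl)octahydro-1-benzoxepin-7(2H)-one, via epoxy alcohol 12 (not isolated), via C6-epimeric oxepane ketones 13 (not isolated)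
Conditions: (+)-camphor-10-sulfonic acid (20 mol %), i-PrOH (3 equiv), CH2Cl2, 0 °C → rt; then K2CO3, MeOH, rt
Reagents that add atoms: none
Why: Acid removes the silyl ether and the freed hydroxyl opens the protonated trisubstituted epoxide at its tertiary carbon (7-endo hydroxy-epoxide cyclisation under electronic control) to give the trans-fused oxepane, and base then equilibrates the ketone α-carbon towards the equatorial allyl epimer cis to the axial angular methyl (the minor epimer is recycled).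

Step 7
Reactants: 14 (3R,5aS,6S,9aS)-3-hydroxy-2,2,5a-trimethyl-6-(prop-2-en-1-yl)octahydro-1-benzoxepin-7(2H)-one
Product: 16 (3R,5aS,6S,7R,9aS)-2,2,5a,7-tetramethyl-6-(prop-2-en-1-yl)-3,7-bis(triethylsilyloxy)decahydro-1-benzoxepine, via bis(bromomagnesium) alkoxide 15 (not isolated)
Conditions: MeMgBr (4 equiv, Et2O), CH2Cl2, −78 → 0 °C; then Et3SiOTf, 2,6-lutidine, 0 °C → rt
Reagents that add atoms: methylmagnesium bromide, C[Mg]Br; triethylsilyl trifluoromethanesulfonate, CC[Si](CC)(CC)OS(=O)(=O)C(F)(F)F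
Why: Grignard addition to the conformationally locked ketone takes the equatorial trajectory because the axial face is blocked by the 1,3-diaxial angular methyl, giving the axial tertiary alcohol, and both magnesium alkoxides are silylated in the same flask.

Step 8
Reactants: 16 (3R,5aS,6S,7R,9aS)-2,2,5a,7-tetramethyl-6-(prop-2-en-1-yl)-3,7-bis(triethylsilyloxy)decahydro-1-benzoxepine
Product: 18 3-[(3R,5aS,6S,7R,9aS)-2,2,5a,7-tetramethyl-3,7-bis(triethylsilyloxy)decahydro-1-benzoxepin-6-yl]propan-1-ol, via B-alkyl-9-BBN adduct 17 (not isolated)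
Conditions: 9-BBN, THF, 0 °C → rt; then NaOH, H2O2, 0 °C
Reagents that add atoms: hydrogen peroxide, OO
Why: Anti-Markovnikov hydroboration–oxidation of the only alkene gives the primary alcohol while the silyl ethers stay intact.

Step 9
Reactants: 18 3-[(3R,5aS,6S,7R,9aS)-2,2,5a,7-tetramethyl-3,7-bis(triethylsilyloxy)decahydro-1-benzoxepin-6-yl]propan-1-ol
Product: 19 3-[(3R,5aS,6S,7R,9aS)-2,2,5a,7-tetramethyl-3,7-bis(triethylsilyloxy)decahydro-1-benzoxepin-6-yl]propyl 2,4,6-triisopropylbenzoate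
Conditions: 2,4,6-triisopropylbenzoic acid, PPh3, diisopropyl azodicarboxylate, THF, 0 °C → rt
Reagents that add atoms: 2,4,6-triisopropylbenzoic acid, CC(C)c1cc(C(C)C)c(C(=O)O)c(C(C)C)c1
Why: Mitsunobu esterification of the primary alcohol installs the hindered benzoate that directs α-lithiation and later serves as the leaving group.

Step 10
Reactants: 20 4-methylpent-1-en-3-one
Product: 21 triisopropyl[(4-methylpenta-1,3-dien-3-yl)oxy]silane
Conditions: i-Pr3SiOTf, Et3N, CH2Cl2, 0 °C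
Reagents that add atoms: triisopropylsilyl trifluoromethanesulfonate, CC(C)[Si](C(C)C)(C(C)C)OS(=O)(=O)C(F)(F)F
Why: Soft enolisation at the only α-hydrogen (the isopropyl methine) gives the cross-conjugated 2-silyloxydiene.

Step 11
Reactants: 21 triisopropyl[(4-methylpenta-1,3-dien-3-yl)oxy]silane; 22 cyclopent-2-en-1-one
Product: 23 (3aS,7aS)-4,4-dimethyl-5-[(triisopropylsilyl)oxy]-2,3,3a,4,7,7a-hexahydro-1H-inden-1-one
Conditions: (S)-1-(2-methylphenyl)-3,3-diphenyltetrahydro-1H,3H-pyrrolo[1,2-c][1,3,2]oxazaborole (20 mol %), HN(SO2CF3)2 (16 mol %), CH2Cl2, −78 → −40 °C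
Reagents that add atoms: none
Why: Enantioselective Diels–Alder reaction catalysed by the protonated oxazaborolidine (possibly stepwise Mukaiyama–Michael then Michael), in which the nucleophilic CMe2 terminus of the silyloxydiene bonds to the enone β-carbon, suprafacial addition fixes the cis ring fusion and catalyst face selection fixes both ring-fusion centres (the catalyst antipode is chosen by the accepted enone-binding model).

Step 12
Reactants: 23 (3aS,7aS)-4,4-dimethyl-5-[(triisopropylsilyl)oxy]-2,3,3a,4,7,7a-hexahydro-1H-inden-1-one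
Product: 25 (3aS,7aS)-4,4-dimethyl-1-methylideneoctahydro-5H-inden-5-one, via methylidene silyl enol ether 24 (not isolated)
Conditions: Cp2TiMe2, toluene, 65 °C; then Bu4NF, AcOH, THF, 0 °C
Reagents that add atoms: dimethyltitanocene, C[Ti+2]C.c1cc[cH-]c1.c1cc[cH-]c1
Why: Petasis methylenation converts the cyclopentanone carbonyl under non-basic conditions (no epimerisation at the ring fusion, the other carbonyl being masked as its enol ether), and fluoride with acetic acid then unmasks the hindered ketone.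

Step 13
Reactants: 25 (3aS,7aS)-4,4-dimethyl-1-methylideneoctahydro-5H-inden-5-one
Product: 26 (1S,3aS,7aS)-1-hydroxy-1,4,4-trimethyloctahydro-5H-inden-5-one
Conditions: Co(acac)2 (20 mol %), PhSiH3, O2 (1 atm), THF, rt
Reagents that add atoms: dioxygen, O=O
Why: Mukaiyama hydration (hydrogen-atom transfer, then O2 capture of the tertiary radical) delivers oxygen to the convex face anti to the C7a–C7 bond and so sets C1 with OH cis to the ring-fusion hydrogens, the epimer that direct methyl addition to the ketone would not give.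

Step 14
Reactants: 26 (1S,3aS,7aS)-1-hydroxy-1,4,4-trimethyloctahydro-5H-inden-5-one
Product: 27 (1S,3aS,7aS)-1,4,4-trimethyl-1-(triethylsilyloxy)octahydro-5H-inden-5-one
Conditions: Et3SiOTf, 2,6-lutidine, CH2Cl2, −78 °C
Reagents that add atoms: triethylsilyl trifluoromethanesulfonate, CC[Si](CC)(CC)OS(=O)(=O)C(F)(F)F
Why: Silylation of the tertiary alcohol so that it cannot quench the organolithium of step 15.

Step 15
Reactants: 19 3-[(3R,5aS,6S,7R,9aS)-2,2,5a,7-tetramethyl-3,7-bis(triethylsilyloxy)decahydro-1-benzoxepin-6-yl]propyl 2,4,6-triisopropylbenzoate; 27 (1S,3aS,7aS)-1,4,4-trimethyl-1-(triethylsilyloxy)octahydro-5H-inden-5-one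
Product: 30 (1S,3aS,5S,8aS)-1,4,4-trimethyl-5-{2-[(3R,5aS,6S,7R,9aS)-2,2,5a,7-tetramethyl-3,7-bis(triethylsilyloxy)decahydro-1-benzoxepin-6-yl]ethyl}-1-(triethylsilyloxy)octahydroazulen-6(1H)-one, via α-lithiated benzoate 28 (not isolated), via lithium alkoxide adduct 29 (not isolated)
Conditions: 19, s-BuLi, (+)-sparteine, Et2O, −78 °C, 5 h; then 27, −78 °C, 2 h; then Me2AlCl, −78 → 0 °C
Reagents that add atoms: none
Why: Proposed new method: carbenoid homologation of a ketone with a sparteine-defined α-lithiated triisopropylbenzoate, in which the (R)-organolithium 28 adds to the hindered carbonyl with retention at carbon, Me2AlCl turns the lithium alkoxide 29 into an aluminium alkoxide that chelates and activates the benzoate carbonyl, and the electron-rich quaternary-carbon–carbinol bond lying anti to the C–O bond migrates with inversion at the carbenoid carbon (anionic semipinacol 1,2-shift), which expands the six-membered ring to the cycloheptanone, joins the two halves and fixes C5; the closest known chemistry is the 1,2-metallate shift of the same lithiated esters on boron (lithiation–borylation), the trialkylaluminium-promoted stereospecific pinacol-type shift of β-mesyloxy alcohols and the ring enlargement of ketones through β-hydroxy selenides.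

Step 16
Reactants: 30 (1S,3aS,5S,8aS)-1,4,4-trimethyl-5-{2-[(3R,5aS,6S,7R,9aS)-2,2,5a,7-tetramethyl-3,7-bis(triethylsilyloxy)decahydro-1-benzoxepin-6-yl]ethyl}-1-(triethylsilyloxy)octahydroazulen-6(1H)-one
Product: 32 (1S,3aS,5S,8aS)-1,4,4-trimethyl-5-{2-[(3R,5aS,6S,7R,9aS)-2,2,5a,7-tetramethyl-3,7-bis(triethylsilyloxy)decahydro-1-benzoxepin-6-yl]ethyl}-1-(triethylsilyloxy)-1,2,3,3a,4,5,8,8a-octahydroazulen-6-yl trifluoromethanesulfonate, via potassium enolate 31 (not isolated)
Conditions: KN(SiMe3)2, THF, −78 °C; then PhN(SO2CF3)2, −78 → 0 °C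
Reagents that add atoms: N-phenylbis(trifluoromethanesulfonimide), O=S(=O)(N(c1ccccc1)S(=O)(=O)C(F)(F)F)C(F)(F)F
Why: Kinetic deprotonation by the bulky amide occurs at the C7 methylene and not at the congested C5 methine next to CMe2, so O-triflation gives the C6=C7 enol triflate with C5 untouched.

Step 17
Reactants: 32 the enol triflate of step 16
Product: 33 (1S,3aS,5R,8aS)-1,4,4,6-tetramethyl-5-{2-[(3R,5aS,6S,7R,9aS)-2,2,5a,7-tetramethyl-3,7-bis(triethylsilyloxy)decahydro-1-benzoxepin-6-yl]ethyl}-1-(triethylsilyloxy)-1,2,3,3a,4,5,8,8a-octahydroazulene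
Conditions: MeMgBr, Fe(acac)3 (10 mol %), THF/NMP, −30 → 0 °C
Reagents that add atoms: methylmagnesium bromide, C[Mg]Br
Why: Iron-catalysed cross-coupling of the alkenyl triflate with the methyl Grignard reagent installs the vinylic methyl group and leaves the silyl ethers alone.

Step 18
Reactants: 33 the tris(triethylsilyl) ether of step 17
Product: 34 (3R,5aS,6S,7R,9aS)-6-{2-[(1S,3aS,5R,8aS)-1-hydroxy-1,4,4,6-tetramethyl-1,2,3,3a,4,5,8,8a-octahydroazulen-5-yl]ethyl}-2,2,5a,7-tetramethyldecahydro-1-benzoxepine-3,7-diol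
Conditions: Bu4NF, THF, 50 °C
Reagents that add atoms: none
Why: Fluoride-mediated desilylation cleaves all three triethylsilyl ethers to give the triol.

Step 19
Reactants: 34 the triol of step 18
Product: 35 (5aS,6S,7R,9aS)-7-hydroxy-6-{2-[(1S,3aS,5R,8aS)-1-hydroxy-1,4,4,6-tetramethyl-1,2,3,3a,4,5,8,8a-octahydroazulen-5-yl]ethyl}-2,2,5a,7-tetramethyloctahydro-1-benzoxepin-3(2H)-one
Conditions: Dess–Martin periodinane, NaHCO3, CH2Cl2, rt
Reagents that add atoms: none
Why: Dess–Martin oxidation converts the only secondary alcohol into the ring-A ketone while the two tertiary alcohols and the trisubstituted alkene are inert, which gives the target.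

**Compound list**
1 | 2-methylcyclohex-2-en-1-one | CC1=CCCCC1=O | starting material
2 | (S)-2-methylcyclohex-2-en-1-ol | CC1=CCCC[C@@H]1O | intermediate
3 | (S)-triethyl[(2-methylcyclohex-2-en-1-yl)oxy]silane | CC1=CCCC[C@@H]1O[Si](CC)(CC)CC | intermediate
4 | (S)-3-methyl-4-(triethylsilyloxy)cyclohex-2-en-1-one | CC1=CC(=O)CC[C@@H]1O[Si](CC)(CC)CC | intermediate
5 | 5-bromo-2-methylpent-2-ene | CC(C)=CCCBr | starting material
6 | allyl iodide | C=CCI | starting material
7 | (4-methylpent-3-en-1-yl)magnesium bromide | CC(C)=CCC[Mg]Br | intermediate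
8 | trimethylsilyl enol ether of the conjugate adduct, (3S,4S) | C[Si](C)(C)OC1=C[C@](C)(CCC=C(C)C)[C@@H](O[Si](CC)(CC)CC)CC1 | intermediate
9 | lithium enolate of the conjugate adduct, (3S,4S) | [Li]OC1=C[C@](C)(CCC=C(C)C)[C@@H](O[Si](CC)(CC)CC)CC1 | intermediate
10 | (3S,4S)-3-methyl-3-(4-methylpent-3-en-1-yl)-2-(prop-2-en-1-yl)-4-(triethylsilyloxy)cyclohexan-1-one, C2 epimers (C2 open in the SMILES) | C=CCC1[C@](C)(CCC=C(C)C)[C@@H](O[Si](CC)(CC)CC)CCC1=O | intermediate
11 | (3S,4S)-3-{2-[(2R)-3,3-dimethyloxiran-2-yl]ethyl}-3-methyl-2-(prop-2-en-1-yl)-4-(triethylsilyloxy)cyclohexan-1-one, C2 epimers | C=CCC1[C@](C)(CC[C@H]2OC2(C)C)[C@@H](O[Si](CC)(CC)CC)CCC1=O | intermediate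
12 | (3S,4S)-3-{2-[(2R)-3,3-dimethyloxiran-2-yl]ethyl}-4-hydroxy-3-methyl-2-(prop-2-en-1-yl)cyclohexan-1-one, C2 epimers | C=CCC1[C@](C)(CC[C@H]2OC2(C)C)[C@@H](O)CCC1=O | intermediate
13 | (3R,5aS,9aS)-3-hydroxy-2,2,5a-trimethyl-6-(prop-2-en-1-yl)octahydro-1-benzoxepin-7(2H)-one, C6 epimers | C=CCC1[C@]2(C)CC[C@@H](O)C(C)(C)O[C@H]2CCC1=O | intermediate
14 | (3R,5aS,6S,9aS)-3-hydroxy-2,2,5a-trimethyl-6-(prop-2-en-1-yl)octahydro-1-benzoxepin-7(2H)-one | C=CC[C@H]1[C@]2(C)CC[C@@H](O)C(C)(C)O[C@H]2CCC1=O | intermediate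
15 | bis(bromomagnesium) alkoxide of the (3R,5aS,6S,7R,9aS)-3,7-diol | C=CC[C@H]1[C@]2(C)CC[C@@H](O[Mg]Br)C(C)(C)O[C@H]2CC[C@@]1(C)O[Mg]Br | intermediate
16 | (3R,5aS,6S,7R,9aS)-2,2,5a,7-tetramethyl-6-(prop-2-en-1-yl)-3,7-bis(triethylsilyloxy)decahydro-1-benzoxepine | C=CC[C@H]1[C@]2(C)CC[C@@H](O[Si](CC)(CC)CC)C(C)(C)O[C@H]2CC[C@@]1(C)O[Si](CC)(CC)CC | intermediate
17 | B-alkyl-9-borabicyclo[3.3.1]nonane adduct of 16 (boron on the terminal carbon) | C(CC[C@H]1[C@]2(C)CC[C@@H](O[Si](CC)(CC)CC)C(C)(C)O[C@H]2CC[C@@]1(C)O[Si](CC)(CC)CC)B1C2CCCC1CCC2 | intermediate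
18 | 3-[(3R,5aS,6S,7R,9aS)-2,2,5a,7-tetramethyl-3,7-bis(triethylsilyloxy)decahydro-1-benzoxepin-6-yl]propan-1-ol | OCCC[C@H]1[C@]2(C)CC[C@@H](O[Si](CC)(CC)CC)C(C)(C)O[C@H]2CC[C@@]1(C)O[Si](CC)(CC)CC | intermediate
19 | 3-[(3R,5aS,6S,7R,9aS)-2,2,5a,7-tetramethyl-3,7-bis(triethylsilyloxy)decahydro-1-benzoxepin-6-yl]propyl 2,4,6-triisopropylbenzoate | CC(C)c1cc(C(C)C)c(C(=O)OCCC[C@H]2[C@]3(C)CC[C@@H](O[Si](CC)(CC)CC)C(C)(C)O[C@H]3CC[C@@]2(C)O[Si](CC)(CC)CC)c(C(C)C)c1 | intermediate
20 | 4-methylpent-1-en-3-one | C=CC(=O)C(C)C | starting material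
21 | triisopropyl[(4-methylpenta-1,3-dien-3-yl)oxy]silane | C=CC(O[Si](C(C)C)(C(C)C)C(C)C)=C(C)C | intermediate
22 | cyclopent-2-en-1-one | O=C1C=CCC1 | starting material
23 | (3aS,7aS)-4,4-dimethyl-5-[(triisopropylsilyl)oxy]-2,3,3a,4,7,7a-hexahydro-1H-inden-1-one (cis-fused) | CC(C)[Si](C(C)C)(C(C)C)OC1=CC[C@H]2[C@H](CCC2=O)C1(C)C | intermediate
24 | triisopropyl{[(3aS,7aS)-4,4-dimethyl-1-methylidene-2,3,3a,4,7,7a-hexahydro-1H-inden-5-yl]oxy}silane | CC(C)[Si](C(C)C)(C(C)C)OC1=CC[C@H]2[C@H](CCC2=C)C1(C)C | intermediate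
25 | (3aS,7aS)-4,4-dimethyl-1-methylideneoctahydro-5H-inden-5-one | O=C1CC[C@H]2[C@H](CCC2=C)C1(C)C | intermediate
26 | (1S,3aS,7aS)-1-hydroxy-1,4,4-trimethyloctahydro-5H-inden-5-one | O=C1CC[C@H]2[C@H](CC[C@]2(C)O)C1(C)C | intermediate
27 | (1S,3aS,7aS)-1,4,4-trimethyl-1-(triethylsilyloxy)octahydro-5H-inden-5-one | O=C1CC[C@H]2[C@H](CC[C@]2(C)O[Si](CC)(CC)CC)C1(C)C | intermediate
28 | (R)-α-lithio derivative of 19 (lithium on the O-bearing carbon of the propyl arm) | CC(C)c1cc(C(C)C)c(C(=O)O[C@H]([Li])CC[C@H]2[C@]3(C)CC[C@@H](O[Si](CC)(CC)CC)C(C)(C)O[C@H]3CC[C@@]2(C)O[Si](CC)(CC)CC)c(C(C)C)c1 | intermediate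
29 | lithium alkoxide from addition of 28 to the carbonyl of 27 (carbinol carbon left open, it is lost in the shift) | CC(C)c1cc(C(C)C)c(C(=O)O[C@H](C2(O[Li])CC[C@H]3[C@H](CC[C@]3(C)O[Si](CC)(CC)CC)C2(C)C)CC[C@H]2[C@]3(C)CC[C@@H](O[Si](CC)(CC)CC)C(C)(C)O[C@H]3CC[C@@]2(C)O[Si](CC)(CC)CC)c(C(C)C)c1 | intermediate
30 | (1S,3aS,5S,8aS)-1,4,4-trimethyl-5-{2-[(3R,5aS,6S,7R,9aS)-2,2,5a,7-tetramethyl-3,7-bis(triethylsilyloxy)decahydro-1-benzoxepin-6-yl]ethyl}-1-(triethylsilyloxy)octahydroazulen-6(1H)-one | O=C1CC[C@H]2[C@H](CC[C@]2(C)O[Si](CC)(CC)CC)C(C)(C)[C@@H]1CC[C@H]1[C@]2(C)CC[C@@H](O[Si](CC)(CC)CC)C(C)(C)O[C@H]2CC[C@@]1(C)O[Si](CC)(CC)CC | intermediate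
31 | potassium C6=C7 enolate of 30 | [K]OC1=CC[C@H]2[C@H](CC[C@]2(C)O[Si](CC)(CC)CC)C(C)(C)[C@@H]1CC[C@H]1[C@]2(C)CC[C@@H](O[Si](CC)(CC)CC)C(C)(C)O[C@H]2CC[C@@]1(C)O[Si](CC)(CC)CC | intermediate
32 | C6=C7 enol trifluoromethanesulfonate of 30, (1S,3aS,5S,8aS) | O=S(=O)(OC1=CC[C@H]2[C@H](CC[C@]2(C)O[Si](CC)(CC)CC)C(C)(C)[C@@H]1CC[C@H]1[C@]2(C)CC[C@@H](O[Si](CC)(CC)CC)C(C)(C)O[C@H]2CC[C@@]1(C)O[Si](CC)(CC)CC)C(F)(F)F | intermediate
33 | tris(triethylsilyl) ether of 34, (1S,3aS,5R,8aS) in the hydroazulene and (3R,5aS,6S,7R,9aS) in the benzoxepane | CC1=CC[C@H]2[C@H](CC[C@]2(C)O[Si](CC)(CC)CC)C(C)(C)[C@@H]1CC[C@H]1[C@]2(C)CC[C@@H](O[Si](CC)(CC)CC)C(C)(C)O[C@H]2CC[C@@]1(C)O[Si](CC)(CC)CC | intermediate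
34 | (3R,5aS,6S,7R,9aS)-6-{2-[(1S,3aS,5R,8aS)-1-hydroxy-1,4,4,6-tetramethyl-1,2,3,3a,4,5,8,8a-octahydroazulen-5-yl]ethyl}-2,2,5a,7-tetramethyldecahydro-1-benzoxepine-3,7-diol | CC1=CC[C@H]2[C@H](CC[C@]2(C)O)C(C)(C)[C@@H]1CC[C@H]1[C@]2(C)CC[C@@H](O)C(C)(C)O[C@H]2CC[C@@]1(C)O | intermediate
35 | (5aS,6S,7R,9aS)-7-hydroxy-6-{2-[(1S,3aS,5R,8aS)-1-hydroxy-1,4,4,6-tetramethyl-1,2,3,3a,4,5,8,8a-octahydroazulen-5-yl]ethyl}-2,2,5a,7-tetramethyloctahydro-1-benzoxepin-3(2H)-one | CC1=CC[C@H]2[C@H](CC[C@]2(C)O)C(C)(C)[C@@H]1CC[C@H]1[C@]2(C)CCC(=O)C(C)(C)O[C@H]2CC[C@@]1(C)O | target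

**Step count and risks**

Total steps: 19. Longest linear sequence: 14 (steps 1–9, then 15–19); the ring D half takes 5 steps (10–14).

Three steps most likely to fail:

Step 15 (new coupling and ring expansion). The adduct may fail to form on the hindered ketone, may close to an epoxide, or the CH2 carbon may migrate instead of the quaternary one. The fallback uses the known selenium-based ring enlargement of ketones, sets out from 18 and 27 and comes back at 30. Alcohol 18 is oxidised with Dess–Martin periodinane to the aldehyde F1, which with MeSeH and ZnCl2 gives the bis(methylseleno)acetal F2. n-BuLi (THF, −78 °C) cleaves one C–Se bond to give the α-(methylseleno)alkyllithium F3, which adds to 27 to give the β-hydroxy selenide F4. AgBF4 on alumina in CH2Cl2 then makes selenium the leaving group and the more substituted ring carbon migrates. This gives 30 together with its C5 epimer, which is separated and recycled by DBU equilibration.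

Step 11 (cycloaddition with a diene whose reacting terminus is fully substituted). Low reactivity or low enantioselectivity is possible. The fallback replaces the cycloaddition by two separate Michael additions, sets out from 21 and 22 and comes back at 25. The same protonated oxazaborolidine is used in Mukaiyama–Michael mode (−78 °C, aqueous HCl quench after the first C–C bond), which needs no s-cis diene, and gives (S)-3-(2-methyl-3-oxopent-4-en-2-yl)cyclopentan-1-one F5. DBU in MeCN closes the six-membered ring by intramolecular Michael addition to the cis-fused (3aS,7aS)-4,4-dimethylhexahydro-1H-indene-1,5(4H)-dione F6. Cp2TiMe2 then methylenates the unhindered cyclopentanone carbonyl selectively (the other carbonyl is shielded by CMe2) to give 25.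

Step 6 (7-endo against 6-exo epoxide opening). The fallback replaces epoxide opening by alkoxymercuration, sets out from 10 and comes back at 14. Ketone 10 is desilylated (pyridinium p-toluenesulfonate, MeOH) to the hydroxy ketone F7. Hg(OCOCF3)2 (MeCN, −20 °C; then aqueous KBr) closes the oxepane by Markovnikov attack of oxygen on the tertiary alkene carbon and gives the bromomercurial F8. O2 with NaBH4 (0.5 equiv, DMF, −20 °C) replaces mercury by hydroxyl, and K2CO3 in MeOH equilibrates the α-centre. This gives 14 and its C3 epimer F9; F9 need not be removed, since C3 ends as the ketone carbon of 35.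

Further compounds
F1 | step 15 | 3-[(3R,5aS,6S,7R,9aS)-2,2,5a,7-tetramethyl-3,7-bis(triethylsilyloxy)decahydro-1-benzoxepin-6-yl]propanal | O=CCC[C@H]1[C@]2(C)CC[C@@H](O[Si](CC)(CC)CC)C(C)(C)O[C@H]2CC[C@@]1(C)O[Si](CC)(CC)CC
F2 | step 15 | bis(methylseleno)acetal of F1 | C[Se]C([Se]C)CC[C@H]1[C@]2(C)CC[C@@H](O[Si](CC)(CC)CC)C(C)(C)O[C@H]2CC[C@@]1(C)O[Si](CC)(CC)CC
F3 | step 15 | α-(methylseleno)alkyllithium from F2 | [Li]C([Se]C)CC[C@H]1[C@]2(C)CC[C@@H](O[Si](CC)(CC)CC)C(C)(C)O[C@H]2CC[C@@]1(C)O[Si](CC)(CC)CC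
F4 | step 15 | β-hydroxy selenide from F3 and 27 | C[Se]C(CC[C@H]1[C@]2(C)CC[C@@H](O[Si](CC)(CC)CC)C(C)(C)O[C@H]2CC[C@@]1(C)O[Si](CC)(CC)CC)C1(O)CC[C@H]2[C@H](CC[C@]2(C)O[Si](CC)(CC)CC)C1(C)C
F5 | step 11 | (S)-3-(2-methyl-3-oxopent-4-en-2-yl)cyclopentan-1-one | C=CC(=O)C(C)(C)[C@H]1CCC(=O)C1
F6 | step 11 | (3aS,7aS)-4,4-dimethylhexahydro-1H-indene-1,5(4H)-dione | O=C1CC[C@H]2[C@H](CCC2=O)C1(C)C
F7 | step 6 | (3S,4S)-4-hydroxy-3-methyl-3-(4-methylpent-3-en-1-yl)-2-(prop-2-en-1-yl)cyclohexan-1-one, C2 epimers | C=CCC1[C@](C)(CCC=C(C)C)[C@@H](O)CCC1=O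
F8 | step 6 | 3-(bromomercurio)-2,2,5a-trimethyl-6-(prop-2-en-1-yl)octahydro-1-benzoxepin-7(2H)-one, (5aS,9aS) | C=CCC1[C@]2(C)CCC([Hg]Br)C(C)(C)O[C@H]2CCC1=O
F9 | step 6 | (3S,5aS,6S,9aS)-3-hydroxy-2,2,5a-trimethyl-6-(prop-2-en-1-yl)octahydro-1-benzoxepin-7(2H)-one | C=CC[C@H]1[C@]2(C)CC[C@H](O)C(C)(C)O[C@H]2CCC1=O
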